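## Retrosynthetic overview

1. The last operations are hydrogenolysis of six benzyl ethers and, before it, formation of the ester bond between the side-chain carbinol oxygen of ring B and the butanoyl carbonyl of the ring A fragment.
2. The strategy rests on ring B, the central 2,4-dihydroxy-6-alkylbenzoate. Its C1–C2–C3 plus the C1 carboxyl are the four carbons of an acetoacetate. Its C4–C5–C6 plus the 2-oxypropyl chain are the six carbons of a 5-oxyhex-2-enoate. The aryl ester flanked at both ortho positions can therefore be made as an ordinary acetoacetate ester before the ring exists.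
3. Ring B is traced back by dehydrogenation to a 2,4-dioxocyclohexane-1-carboxylate. This is opened at C1–C6 (Michael) and C3–C4 (Claisen) to the acetoacetate of the hydroxybutanoate–ring C alcohol and a phenyl (R)-5-silyloxyhex-2-enoate.
4. The acetoacetate comes from the ring C aryl bromide, (R)-propylene oxide, (R)-3-hydroxybutanoate and an acetylketene source. The enoate comes from the same hydroxybutanoate by reduction and Wittig olefination. The ring A acid comes from methyl orsellinate and tert-butyl (R)-3-hydroxybutanoate.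
5. Rings A and C are bought as arenes. Ring B is the only ring formed: it closes as a saturated dione and is then aromatized.

Key step: step 10

Remark: CIP analysis of the SMILES gives (R) at all four carbinol carbons. Each is taken from the chiral pool, and no step breaks a C–O bond at a stereocentre.

Shorthand in names: "chain C ester" means the ester formed at the free hydroxyl of (R)-1-[3,5-bis(benzyloxy)phenyl]propan-2-yl (R)-3-hydroxybutanoate.

## Route

**Step 1**
Reactants: 1 methyl (R)-3-hydroxybutanoate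
Product: 2 methyl (R)-3-(tert-butyldimethylsilyloxy)butanoate
Conditions: TBSCl (1.2 equiv), imidazole (2.5 equiv), DMF, 0 °C → rt
Reagents that add atoms: tert-butyldimethylsilyl chloride, CC(C)(C)[Si](C)(C)Cl
Why: Imidazole-promoted O-silylation of a secondary alcohol leaves the C–O bond at the stereocentre intact, so (R) is retained.

**Step 2**
Reactants: 2 methyl (R)-3-(tert-butyldimethylsilyloxy)butanoate
Product: 3 (R)-3-(tert-butyldimethylsilyloxy)butanoic acid
Conditions: LiOH·H2O (2 equiv), THF/MeOH/H2O, 0 °C → rt; 1 M HCl to pH 3 at 0 °C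
Reagents that add atoms: lithium hydroxide, [Li+].[OH-]
Why: Saponification of the unhindered methyl ester outruns E1cB loss of the poor silanolate leaving group, and the TBS ether survives the brief cold acidification.

**Step 3**
Reactants: 4 1,3-bis(benzyloxy)-5-bromobenzene; 5 (R)-propylene oxide
Product: 7 (R)-1-[3,5-bis(benzyloxy)phenyl]propan-2-ol, via arylmagnesium bromide 6 (not isolated)
Conditions: Mg, cat. I2, THF, reflux; CuI (0.1 equiv), −30 °C; 5 (1.3 equiv), −30 → 0 °C; H2O/aq. NH4Cl
Reagents that add atoms: none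
Why: Copper-catalysed Grignard opening of a terminal epoxide is an SN2 attack at the unsubstituted CH2, so the carbinol centre of 5 is carried over unchanged as (R).

**Step 4**
Reactants: 7 (R)-1-[3,5-bis(benzyloxy)phenyl]propan-2-ol; 3 (R)-3-(tert-butyldimethylsilyloxy)butanoic acid
Product: 8 (R)-1-[3,5-bis(benzyloxy)phenyl]propan-2-yl (R)-3-(tert-butyldimethylsilyloxy)butanoate
Conditions: DIC (1.2 equiv), DMAP (0.1 equiv), CH2Cl2, 0 °C → rt
Reagents that add atoms: none
Why: In this Steglich esterification of an unhindered secondary alcohol the acyl C–O bond is the one formed, so both carbinol centres keep their configuration, and the β-silyloxy group is too poor a leaving group to eliminate.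

**Step 5**
Reactants: 8 (R)-1-[3,5-bis(benzyloxy)phenyl]propan-2-yl (R)-3-(tert-butyldimethylsilyloxy)butanoate
Product: 9 (R)-1-[3,5-bis(benzyloxy)phenyl]propan-2-yl (R)-3-hydroxybutanoate
Conditions: HF·pyridine, THF, 0 °C → rt
Reagents that add atoms: none
Why: Fluoride-driven Si–O cleavage in a mildly acidic medium frees the β-hydroxy ester without the retro-aldol or elimination that basic fluoride sources could cause.

**Step 6**
Reactants: 9 (R)-1-[3,5-bis(benzyloxy)phenyl]propan-2-yl (R)-3-hydroxybutanoate; 10 2,2,6-trimethyl-4H-1,3-dioxin-4-one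
Product: 12 (R)-1-[3,5-bis(benzyloxy)phenyl]propan-2-yl (R)-3-(3-oxobutanoyloxy)butanoate, via acetylketene 11 (not isolated)
Conditions: 10 (1.3 equiv), toluene, 110 °C, acetone distilled off
Reagents that add atoms: none
Why: Thermal retro-hetero-Diels–Alder cleavage of the dioxinone releases acetylketene, which the open secondary alcohol captures under neutral conditions (acetoacetylation), so the future hindered aryl ester bond is made without base or activation.

**Step 7**
Reactants: 2 methyl (R)-3-(tert-butyldimethylsilyloxy)butanoate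
Product: 13 (R)-3-(tert-butyldimethylsilyloxy)butanal
Conditions: i-Bu2AlH (1.05 equiv), CH2Cl2, −78 °C; aq. potassium sodium tartrate
Reagents that add atoms: none
Why: Partial ester reduction stops at the tetrahedral aluminium hemiacetal at −78 °C, and this collapses to the aldehyde only on work-up.

**Step 8**
Reactants: 14 phenyl bromoacetate
Product: 16 phenyl (triphenyl-λ5-phosphanylidene)acetate, via phosphonium bromide 15 (not isolated)
Conditions: PPh3 (1.0 equiv), toluene, rt; crude salt in CH2Cl2 shaken briefly with cold aq. Na2CO3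
Reagents that add atoms: triphenylphosphine, c1ccc(cc1)P(c1ccccc1)c1ccccc1
Why: This stabilized-ylide preparation combines SN2 quaternization of PPh3 with carbonate deprotonation of the acidic phosphonium salt, and the short, cold, two-phase base contact spares the phenyl ester.

**Step 9**
Reactants: 13 (R)-3-(tert-butyldimethylsilyloxy)butanal; 16 phenyl (triphenyl-λ5-phosphanylidene)acetate
Product: 17 phenyl (R,E)-5-(tert-butyldimethylsilyloxy)hex-2-enoate
Conditions: 16 (1.2 equiv), CH2Cl2, rt
Reagents that add atoms: none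
Why: Wittig olefination with a stabilized ylide is E-selective and essentially neutral, so the β-silyloxy aldehyde should not eliminate, and the alkene geometry is consumed in step 10 in any case.

**Step 10**
Reactants: 12 (R)-1-[3,5-bis(benzyloxy)phenyl]propan-2-yl (R)-3-(3-oxobutanoyloxy)butanoate; 17 phenyl (R,E)-5-(tert-butyldimethylsilyloxy)hex-2-enoate
Product: 19 chain C ester of 6-[(R)-2-(tert-butyldimethylsilyloxy)propyl]-2,4-dioxocyclohexane-1-carboxylic acid (C1/C6 epimers), via Michael adduct 18 (not isolated)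
Conditions: 12 (1.0 equiv) and 17 (1.3 equiv) premixed, Cs2CO3 (1.0 equiv), 4 Å MS, MeCN (0.5 M), 0 °C → rt, then 40 °C until 18 is consumed; cold 1 M HCl
Reagents that add atoms: none
Why: Cs2CO3 removes only the C2–H of the acetoacetate, the enolate adds to C3 of 17 (ring bond C1–C6), and after proton transfer the small equilibrium share of the methyl-ketone enolate of 18 attacks the phenyl ester carbonyl and expels phenoxide (ring bond C3–C4). This is the classical Michael–Claisen (formal 3+3) annulation of acetoacetates with crotonate-type esters to dihydroresorcylates, normally run with alkoxide on alkyl esters; here the aryl ester supplies the extra electrophilicity and leaving-group ability that allow carbonate to replace alkoxide. Ring B closes in a 6-(enolendo)-exo-trig mode. The new centres C1 and C6 are not controlled (C6 feels only weak 1,3-induction from the silyloxy carbinol and C1 equilibrates through the enol), both are erased in step 11, and the three carbinol centres carry no acidic hydrogen. Among the four ester carbonyls only the phenyl ester is activated and placed for a six-membered C-acylation; O-acylation of the adduct enolate is reversible because the released phenoxide reopens the O-acyl product, whereas C-acylation becomes irreversible once the vinylogous acid 19 is deprotonated, which also consumes the phenoxide. One equivalent of base, premixing with excess 17 and high concentration should keep three side reactions slower than the bimolecular Michael step: E1cB loss of the β-acyloxy group, vinylogous loss of the silyloxy group from 17, and Dieckmann attack of the unreacted enolate on the butanoate ester.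

**Step 11**
Reactants: 19 chain C ester of 6-[(R)-2-(tert-butyldimethylsilyloxy)propyl]-2,4-dioxocyclohexane-1-carboxylic acid
Product: 22 chain C ester of 6-[(R)-2-(tert-butyldimethylsilyloxy)propyl]-2,4-dihydroxybenzoic acid, via bis(trimethylsilyl) dienol ether 20 (not isolated), via bis(trimethylsilyl) resorcylate 21 (not isolated)
Conditions: N,O-bis(trimethylsilyl)acetamide (4 equiv), toluene, rt → 40 °C; DDQ (1.1 equiv), 0 °C → rt; aq. citric acid/THF
Reagents that add atoms: none
Why: In this silylation-mediated DDQ dehydrogenation, double O-silylation fixes ring B as the cyclohexa-1,3-diene 20, DDQ abstracts hydride from C6–H to give a pentadienyl cation stabilized by the silyloxy groups on C2 and C4, loss of a C5 proton gives arene 21, the aryl TMS ethers fall off on acidic work-up, and the benzyl aryl ethers, the alkyl TBS ether and the esters are inert.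

**Step 12**
Reactants: 22 chain C ester of 6-[(R)-2-(tert-butyldimethylsilyloxy)propyl]-2,4-dihydroxybenzoic acid
Product: 23 chain C ester of 2,4-bis(benzyloxy)-6-[(R)-2-(tert-butyldimethylsilyloxy)propyl]benzoic acid
Conditions: BnBr (2.5 equiv), K2CO3 (3 equiv), cat. n-Bu4NI, DMF, rt → 45 °C
Reagents that add atoms: benzyl bromide, BrCc1ccccc1
Why: In this Williamson etherification carbonate deprotonates only the two phenols, which are far more acidic than the ester α-hydrogens, so the β-acyloxy ester should persist, and the silyl ether blocks lactonization.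

**Step 13**
Reactants: 24 methyl orsellinate (methyl 2,4-dihydroxy-6-methylbenzoate)
Product: 25 methyl 2,4-bis(benzyloxy)-6-methylbenzoate
Conditions: BnBr (2.5 equiv), K2CO3 (3 equiv), DMF, 60 °C
Reagents that add atoms: benzyl bromide, BrCc1ccccc1
Why: Williamson etherification of both phenols needs mild heating for the hydrogen-bonded 2-OH.

**Step 14**
Reactants: 25 methyl 2,4-bis(benzyloxy)-6-methylbenzoate
Product: 26 2,4-bis(benzyloxy)-6-methylbenzoic acid
Conditions: KOH (10 equiv), DMSO/H2O, 90 °C; 1 M HCl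
Reagents that add atoms: potassium hydroxide, [K+].[OH-]
Why: Forced saponification of the hindered methyl benzoate with poorly solvated hydroxide is acceptable because the substrate has no other base-sensitive group.

**Step 15**
Reactants: 26 2,4-bis(benzyloxy)-6-methylbenzoic acid; 27 tert-butyl (R)-3-hydroxybutanoate
Product: 29 (R)-4-tert-butoxy-4-oxobutan-2-yl 2,4-bis(benzyloxy)-6-methylbenzoate, via acid chloride 28 (not isolated)
Conditions: (COCl)2, cat. DMF, CH2Cl2, 0 °C → rt, evaporate; 27, Et3N (2 equiv), DMAP (0.5 equiv), CH2Cl2, 0 °C → rt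
Reagents that add atoms: none
Why: DMAP-catalysed acylation by the electron-rich hindered aroyl chloride forms the acyl C–O bond, so the carbinol centre of 27 stays (R), and Et3N is too weak to eliminate the β-aroyloxy tert-butyl ester.

**Step 16**
Reactants: 29 (R)-4-tert-butoxy-4-oxobutan-2-yl 2,4-bis(benzyloxy)-6-methylbenzoate
Product: 30 (R)-3-[2,4-bis(benzyloxy)-6-methylbenzoyloxy]butanoic acid
Conditions: TFA/CH2Cl2 1:4, 0 °C → rt
Reagents that add atoms: none
Why: Acidolysis of the tert-butyl ester (AAL1, loss of isobutene) avoids any base near the β-aroyloxy unit, and the benzyl aryl ethers tolerate short exposure to dilute TFA.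

**Step 17**
Reactants: 23 chain C ester of 2,4-bis(benzyloxy)-6-[(R)-2-(tert-butyldimethylsilyloxy)propyl]benzoic acid
Product: 31 chain C ester of 2,4-bis(benzyloxy)-6-[(R)-2-hydroxypropyl]benzoic acid
Conditions: HF·pyridine, pyridine, THF, 0 °C → rt; cold aq. NaHCO3 wash, used at once
Reagents that add atoms: none
Why: Buffered acidic fluoride desilylation never generates an alkoxide, which should hold back attack of the freed side-chain hydroxyl on the neighbouring ring B ester.

**Step 18**
Reactants: 31 chain C ester of 2,4-bis(benzyloxy)-6-[(R)-2-hydroxypropyl]benzoic acid; 30 (R)-3-[2,4-bis(benzyloxy)-6-methylbenzoyloxy]butanoic acid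
Product: 32 hexa-O-benzyl Hansforester A
Conditions: 30 (1.5 equiv), DIC (1.6 equiv), DMAP (0.3 equiv), DMAP·HCl (0.3 equiv), CH2Cl2, 0 °C → rt
Reagents that add atoms: none
Why: In this Steglich esterification the DMAP·HCl buffer keeps the medium close to neutral, which tempers both E1cB loss of the aroyloxy group from the activated acid and lactonization of 31, and all four carbinol centres are untouched.

**Step 19**
Reactants: 32 hexa-O-benzyl Hansforester A
Product: 33 Hansforester A
Conditions: H2 (1 atm), Pd/C (10 wt %), EtOAc/EtOH, rt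
Reagents that add atoms: none
Why: Catalytic hydrogenolysis cleaves the six benzyl aryl ethers, while the four ester C–O bonds sit on homobenzylic or purely aliphatic carbons and are not hydrogenolysed.

## Compound list

1 | methyl (R)-3-hydroxybutanoate | C[C@@H](O)CC(=O)OC | starting material
2 | methyl (R)-3-(tert-butyldimethylsilyloxy)butanoate | CC(C)(C)[Si](C)(C)O[C@H](C)CC(=O)OC | intermediate
3 | (R)-3-(tert-butyldimethylsilyloxy)butanoic acid | CC(C)(C)[Si](C)(C)O[C@H](C)CC(=O)O | intermediate
4 | 1,3-bis(benzyloxy)-5-bromobenzene | Brc1cc(OCc2ccccc2)cc(OCc2ccccc2)c1 | starting material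
5 | (R)-propylene oxide | C[C@@H]1CO1 | starting material
6 | 3,5-bis(benzyloxy)phenylmagnesium bromide | Br[Mg]c1cc(OCc2ccccc2)cc(OCc2ccccc2)c1 | intermediate
7 | (R)-1-[3,5-bis(benzyloxy)phenyl]propan-2-ol | O[C@H](C)Cc1cc(OCc2ccccc2)cc(OCc2ccccc2)c1 | intermediate
8 | (R)-1-[3,5-bis(benzyloxy)phenyl]propan-2-yl (R)-3-(tert-butyldimethylsilyloxy)butanoate | CC(C)(C)[Si](C)(C)O[C@H](C)CC(=O)O[C@H](C)Cc1cc(OCc2ccccc2)cc(OCc2ccccc2)c1 | intermediate
9 | (R)-1-[3,5-bis(benzyloxy)phenyl]propan-2-yl (R)-3-hydroxybutanoate | O[C@H](C)CC(=O)O[C@H](C)Cc1cc(OCc2ccccc2)cc(OCc2ccccc2)c1 | intermediate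
10 | 2,2,6-trimethyl-4H-1,3-dioxin-4-one | CC1=CC(=O)OC(C)(C)O1 | starting material
11 | acetylketene | CC(=O)C=C=O | intermediate
12 | (R)-1-[3,5-bis(benzyloxy)phenyl]propan-2-yl (R)-3-(3-oxobutanoyloxy)butanoate | CC(=O)CC(=O)O[C@H](C)CC(=O)O[C@H](C)Cc1cc(OCc2ccccc2)cc(OCc2ccccc2)c1 | intermediate
13 | (R)-3-(tert-butyldimethylsilyloxy)butanal | CC(C)(C)[Si](C)(C)O[C@H](C)CC=O | intermediate
14 | phenyl bromoacetate | BrCC(=O)Oc1ccccc1 | starting material
15 | (2-oxo-2-phenoxyethyl)triphenylphosphonium bromide | O=C(C[P+](c1ccccc1)(c1ccccc1)c1ccccc1)Oc1ccccc1.[Br-] | intermediate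
16 | phenyl (triphenyl-λ5-phosphanylidene)acetate | O=C(C=P(c1ccccc1)(c1ccccc1)c1ccccc1)Oc1ccccc1 | intermediate
17 | phenyl (R,E)-5-(tert-butyldimethylsilyloxy)hex-2-enoate | CC(C)(C)[Si](C)(C)O[C@H](C)C/C=C/C(=O)Oc1ccccc1 | intermediate
18 | Michael adduct: 5-phenyl 1-(chain C) diester of 2-acetyl-3-[(R)-2-(tert-butyldimethylsilyloxy)propyl]pentanedioic acid (C2/C3 epimers) | CC(C)(C)[Si](C)(C)O[C@H](C)CC(CC(=O)Oc1ccccc1)C(C(C)=O)C(=O)O[C@H](C)CC(=O)O[C@H](C)Cc1cc(OCc2ccccc2)cc(OCc2ccccc2)c1 | intermediate
19 | chain C ester of 6-[(R)-2-(tert-butyldimethylsilyloxy)propyl]-2,4-dioxocyclohexane-1-carboxylic acid (C1/C6 epimers) | CC(C)(C)[Si](C)(C)O[C@H](C)CC1CC(=O)CC(=O)C1C(=O)O[C@H](C)CC(=O)O[C@H](C)Cc1cc(OCc2ccccc2)cc(OCc2ccccc2)c1 | intermediate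
20 | chain C ester of 6-[(R)-2-(tert-butyldimethylsilyloxy)propyl]-2,4-bis(trimethylsilyloxy)cyclohexa-1,3-diene-1-carboxylic acid (C6 epimers) | CC(C)(C)[Si](C)(C)O[C@H](C)CC1CC(O[Si](C)(C)C)=CC(O[Si](C)(C)C)=C1C(=O)O[C@H](C)CC(=O)O[C@H](C)Cc1cc(OCc2ccccc2)cc(OCc2ccccc2)c1 | intermediate
21 | chain C ester of 6-[(R)-2-(tert-butyldimethylsilyloxy)propyl]-2,4-bis(trimethylsilyloxy)benzoic acid | CC(C)(C)[Si](C)(C)O[C@H](C)Cc1cc(O[Si](C)(C)C)cc(O[Si](C)(C)C)c1C(=O)O[C@H](C)CC(=O)O[C@H](C)Cc1cc(OCc2ccccc2)cc(OCc2ccccc2)c1 | intermediate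
22 | chain C ester of 6-[(R)-2-(tert-butyldimethylsilyloxy)propyl]-2,4-dihydroxybenzoic acid | CC(C)(C)[Si](C)(C)O[C@H](C)Cc1cc(O)cc(O)c1C(=O)O[C@H](C)CC(=O)O[C@H](C)Cc1cc(OCc2ccccc2)cc(OCc2ccccc2)c1 | intermediate
23 | chain C ester of 2,4-bis(benzyloxy)-6-[(R)-2-(tert-butyldimethylsilyloxy)propyl]benzoic acid | CC(C)(C)[Si](C)(C)O[C@H](C)Cc1cc(OCc2ccccc2)cc(OCc2ccccc2)c1C(=O)O[C@H](C)CC(=O)O[C@H](C)Cc1cc(OCc2ccccc2)cc(OCc2ccccc2)c1 | intermediate
24 | methyl orsellinate | Cc1cc(O)cc(O)c1C(=O)OC | starting material
25 | methyl 2,4-bis(benzyloxy)-6-methylbenzoate | Cc1cc(OCc2ccccc2)cc(OCc2ccccc2)c1C(=O)OC | intermediate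
26 | 2,4-bis(benzyloxy)-6-methylbenzoic acid | Cc1cc(OCc2ccccc2)cc(OCc2ccccc2)c1C(=O)O | intermediate
27 | tert-butyl (R)-3-hydroxybutanoate | C[C@@H](O)CC(=O)OC(C)(C)C | starting material
28 | 2,4-bis(benzyloxy)-6-methylbenzoyl chloride | Cc1cc(OCc2ccccc2)cc(OCc2ccccc2)c1C(=O)Cl | intermediate
29 | (R)-4-tert-butoxy-4-oxobutan-2-yl 2,4-bis(benzyloxy)-6-methylbenzoate | Cc1cc(OCc2ccccc2)cc(OCc2ccccc2)c1C(=O)O[C@H](C)CC(=O)OC(C)(C)C | intermediate
30 | (R)-3-[2,4-bis(benzyloxy)-6-methylbenzoyloxy]butanoic acid | Cc1cc(OCc2ccccc2)cc(OCc2ccccc2)c1C(=O)O[C@H](C)CC(=O)O | intermediate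
31 | chain C ester of 2,4-bis(benzyloxy)-6-[(R)-2-hydroxypropyl]benzoic acid | O[C@H](C)Cc1cc(OCc2ccccc2)cc(OCc2ccccc2)c1C(=O)O[C@H](C)CC(=O)O[C@H](C)Cc1cc(OCc2ccccc2)cc(OCc2ccccc2)c1 | intermediate
32 | hexa-O-benzyl Hansforester A | Cc1cc(OCc2ccccc2)cc(OCc2ccccc2)c1C(=O)O[C@H](C)CC(=O)O[C@H](C)Cc1cc(OCc2ccccc2)cc(OCc2ccccc2)c1C(=O)O[C@H](C)CC(=O)O[C@H](C)Cc1cc(OCc2ccccc2)cc(OCc2ccccc2)c1 | intermediate
33 | Hansforester A | Cc1cc(O)cc(O)c1C(=O)O[C@H](C)CC(=O)O[C@H](C)Cc1cc(O)cc(O)c1C(=O)O[C@H](C)CC(=O)O[C@H](C)Cc1cc(O)cc(O)c1 | target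

## Step count

Total step count: 19.
Longest linear sequence: 11 steps (1, 2, 4, 5, 6, 10, 11, 12, 17, 18, 19).

## Steps most likely to fail

**Step 10.** Conjugate addition to the β-branched enoate may be too slow at the low basicity that the β-acyloxy ester tolerates. In that case elimination of the acyloxy group, Dieckmann attack of the acetoacetate enolate on the butanoate ester, or persistent O-acylation in place of C-acylation could take over.

The fallback builds ring B directly at the arene oxidation level by ketene trapping and aldol aromatization. It sets out from alcohol 9 (with 3 and 10 as partners) and comes back at resorcylate 22, so steps 6 to 11 fall away. Dioxinone 10 is deprotonated with LiN(SiMe3)2 in THF at −78 °C and C-acetylated with acetyl chloride to 2,2-dimethyl-6-(2-oxopropyl)-4H-1,3-dioxin-4-one F1. Acid 3 is converted with carbonyldiimidazole and MeONHMe·HCl into the Weinreb amide (R)-3-(tert-butyldimethylsilyloxy)-N-methoxy-N-methylbutanamide F2. The dianion of F1 (two equivalents of LiN(i-Pr)2) is acylated at its terminal carbon by F2 to give the diketo-dioxinone F3. Heating F3 with 9 in toluene at 110 °C releases the acylketene F4, which 9 captures as the 3,5,7-trioxo ester F5. Et3N and then dilute acid bring about aldol condensation of C2 onto the C7 ketone, dehydration and enolization to 22.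

**Step 11.** The second O-silylation may stay incomplete, the quinone may add to the nucleophilic C3 instead of abstracting hydride from C6, or the liberated resorcylate may be over-oxidized.

The fallback replaces hydride abstraction by a selenoxide syn-elimination on a mono-protected ring. It sets out from 19 and comes back at 23. Mitsunobu O-alkylation of the vinylogous acid with benzyl alcohol (PPh3, DIAD, THF) should go mainly to the C4 oxygen, remote from the ester, and give the 4-benzyloxy-2-oxocyclohex-3-ene-1-carboxylate F6. PhSeCl/pyridine in CH2Cl2 selenenylates the remaining β-keto ester position C1, anti to the C6 side chain, to give the C1 selenide F7. H2O2 at 0 °C gives the selenoxide F8, which eliminates toward the syn C6–H and tautomerizes to the 4-benzyloxy-2-hydroxybenzoate F9. Benzylation of the 2-OH under the conditions of step 12 gives 23.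

**Step 18.** Acylation of the congested side-chain alcohol may be slow. This would leave time for lactonization onto the ring B ester and for E1cB loss of the aroyloxy group from the activated acid.

The fallback attaches the chain in two pieces. It sets out from 31 and comes back at 32. Alcohol 31 is esterified at once with an excess of silyloxy acid 3 (DIC, full DMAP loading). This acid has no good β-leaving group and can be pushed hard, and it gives the silyl-protected hydroxybutanoate F10. HF·pyridine then frees the terminal alcohol F11, which is no longer placed for lactonization. Acylation with acid chloride 28 (Et3N, DMAP, as in step 15) gives 32.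

## Further compounds

F1 | step 10 | 2,2-dimethyl-6-(2-oxopropyl)-4H-1,3-dioxin-4-one | CC(=O)CC1=CC(=O)OC(C)(C)O1
F2 | step 10 | (R)-3-(tert-butyldimethylsilyloxy)-N-methoxy-N-methylbutanamide | CC(C)(C)[Si](C)(C)O[C@H](C)CC(=O)N(C)OC
F3 | step 10 | 6-[(R)-6-(tert-butyldimethylsilyloxy)-2,4-dioxoheptyl]-2,2-dimethyl-4H-1,3-dioxin-4-one | CC(C)(C)[Si](C)(C)O[C@H](C)CC(=O)CC(=O)CC1=CC(=O)OC(C)(C)O1
F4 | step 10 | (R)-9-(tert-butyldimethylsilyloxy)-3,5,7-trioxodec-1-en-1-one (acylketene) | CC(C)(C)[Si](C)(C)O[C@H](C)CC(=O)CC(=O)CC(=O)C=C=O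
F5 | step 10 | chain C ester of (R)-9-(tert-butyldimethylsilyloxy)-3,5,7-trioxodecanoic acid | CC(C)(C)[Si](C)(C)O[C@H](C)CC(=O)CC(=O)CC(=O)CC(=O)O[C@H](C)CC(=O)O[C@H](C)Cc1cc(OCc2ccccc2)cc(OCc2ccccc2)c1
F6 | step 11 | chain C ester of 4-benzyloxy-6-[(R)-2-(tert-butyldimethylsilyloxy)propyl]-2-oxocyclohex-3-ene-1-carboxylic acid (C1/C6 epimers) | CC(C)(C)[Si](C)(C)O[C@H](C)CC1CC(OCc2ccccc2)=CC(=O)C1C(=O)O[C@H](C)CC(=O)O[C@H](C)Cc1cc(OCc2ccccc2)cc(OCc2ccccc2)c1
F7 | step 11 | chain C ester of 4-benzyloxy-6-[(R)-2-(tert-butyldimethylsilyloxy)propyl]-2-oxo-1-(phenylselanyl)cyclohex-3-ene-1-carboxylic acid | CC(C)(C)[Si](C)(C)O[C@H](C)CC1CC(OCc2ccccc2)=CC(=O)C1([Se]c2ccccc2)C(=O)O[C@H](C)CC(=O)O[C@H](C)Cc1cc(OCc2ccccc2)cc(OCc2ccccc2)c1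
F8 | step 11 | selenoxide of F7 | CC(C)(C)[Si](C)(C)O[C@H](C)CC1CC(OCc2ccccc2)=CC(=O)C1([Se](=O)c2ccccc2)C(=O)O[C@H](C)CC(=O)O[C@H](C)Cc1cc(OCc2ccccc2)cc(OCc2ccccc2)c1
F9 | step 11 | chain C ester of 4-benzyloxy-6-[(R)-2-(tert-butyldimethylsilyloxy)propyl]-2-hydroxybenzoic acid | CC(C)(C)[Si](C)(C)O[C@H](C)Cc1cc(OCc2ccccc2)cc(O)c1C(=O)O[C@H](C)CC(=O)O[C@H](C)Cc1cc(OCc2ccccc2)cc(OCc2ccccc2)c1
F10 | step 18 | chain C ester of 2,4-bis(benzyloxy)-6-{(R)-2-[(R)-3-(tert-butyldimethylsilyloxy)butanoyloxy]propyl}benzoic acid | CC(C)(C)[Si](C)(C)O[C@H](C)CC(=O)O[C@H](C)Cc1cc(OCc2ccccc2)cc(OCc2ccccc2)c1C(=O)O[C@H](C)CC(=O)O[C@H](C)Cc1cc(OCc2ccccc2)cc(OCc2ccccc2)c1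
F11 | step 18 | chain C ester of 2,4-bis(benzyloxy)-6-{(R)-2-[(R)-3-hydroxybutanoyloxy]propyl}benzoic acid | O[C@H](C)CC(=O)O[C@H](C)Cc1cc(OCc2ccccc2)cc(OCc2ccccc2)c1C(=O)O[C@H](C)CC(=O)O[C@H](C)Cc1cc(OCc2ccccc2)cc(OCc2ccccc2)c1
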